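Everything rests on cutting the C2–C3 bond of the dihydrobenzofuran. C2 is an O-benzylic carbon, bound to O1 and to the guaiacyl ring A, and it lies 1,5 to C3 through C3a, C7a and O1; a rhodium carbenoid generated at C3 can therefore insert into one of the two enantiotopic C2–H bonds. This one operation closes the dihydrofuran ring, forms C2–C3 and fixes C2, while C3 is adjusted afterwards by epimerisation. The precursor is a methyl aryldiazoacetate whose benzene ring (ring B) carries the ortho benzyloxy group with MOM-protected ring A, the C7 methoxy group and a C5 bromide reserved for a late Heck coupling.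

Key step: step 8

Numbering used: O1, C2, C3, C3a, C4–C7, C7a; ring A is the guaiacyl group on C2, ring B the benzo ring. The target is (2R,3S), trans.

Assumption: Rh2(S-PTTL)4 is taken to select the benzylic hydrogen that leads to 2R. If the first run shows 2S, the mirror-image catalyst Rh2(R-PTTL)4 is used and nothing else changes.

Step 1
Reactants: 1 vanillin (4-hydroxy-3-methoxybenzaldehyde)
Product: 2 MOM-vanillin [3-methoxy-4-(methoxymethoxy)benzaldehyde]
Conditions: MOMCl, iPr2NEt, CH2Cl2, 0 °C to rt
Reagents that add atoms: chloromethyl methyl ether, COCCl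
Why: Williamson-type O-alkylation of the acidic phenol gives a MOM acetal that withstands the carbonate, hot chloride, DBU, methoxide and hydride used later and keeps the para oxygen of ring A electron-donating for the key step.

Step 2
Reactants: 2 MOM-vanillin
Product: 3 benzylic alcohol, [3-methoxy-4-(methoxymethoxy)phenyl]methanol
Conditions: NaBH4, MeOH, 0 °C
Reagents that add atoms: none
Why: Borohydride reduction of an aromatic aldehyde is chemoselective and leaves the acetal untouched.

Step 3
Reactants: 4 4-bromo-2-methoxyphenol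
Product: 5 4-bromo-2-iodo-6-methoxyphenol
Conditions: I2, KI, NaHCO3, THF–H2O, rt
Reagents that add atoms: iodine, II
Why: Electrophilic aromatic iodination under phenoxide control goes to the only free position ortho to the hydroxy group, the para position being blocked by bromine.

Step 4
Reactants: 5 4-bromo-2-iodo-6-methoxyphenol; 3 [3-methoxy-4-(methoxymethoxy)phenyl]methanol
Product: 6 aryl benzyl ether, 5-bromo-1-iodo-3-methoxy-2-{[3-methoxy-4-(methoxymethoxy)phenyl]methoxy}benzene
Conditions: PPh3, DIAD, THF, 0 °C to rt
Reagents that add atoms: none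
Why: Mitsunobu etherification joins the acidic ortho-halophenol to the primary benzylic alcohol under neutral conditions, which avoids a labile electron-rich benzyl bromide and saves a step.

Step 5
Reactants: 6 aryl benzyl ether (aryl iodide); 7 dimethyl malonate
Product: 8 dimethyl 2-(5-bromo-3-methoxy-2-{[3-methoxy-4-(methoxymethoxy)phenyl]methoxy}phenyl)propanedioate
Conditions: CuI (10 mol %), picolinic acid (20 mol %), Cs2CO3, dioxane, 60 °C
Reagents that add atoms: none
Why: Copper-catalysed Hurtley-type arylation of the malonate enolate takes place at the C–I bond only, since the C–Br bond does not react with the copper catalyst at this temperature.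

Step 6
Reactants: 8 dimethyl arylmalonate
Product: 9 methyl 2-(5-bromo-3-methoxy-2-{[3-methoxy-4-(methoxymethoxy)phenyl]methoxy}phenyl)acetate
Conditions: LiCl, H2O, DMSO, 130 °C
Reagents that add atoms: none
Why: Krapcho dealkoxycarbonylation removes one ester by chloride demethylation and loss of CO2 under near-neutral conditions that spare the acetal, both ethers and the bromide.

Step 7
Reactants: 9 methyl arylacetate
Product: 10 methyl 2-diazo-2-(5-bromo-3-methoxy-2-{[3-methoxy-4-(methoxymethoxy)phenyl]methoxy}phenyl)acetate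
Conditions: p-ABSA, DBU, MeCN, 0 °C to rt
Reagents that add atoms: 4-acetamidobenzenesulfonyl azide (p-ABSA), CC(=O)Nc1ccc(cc1)S(=O)(=O)N=[N+]=[N-]
Why: Regitz diazo transfer to the methylene activated by both aryl and ester is the standard entry to aryldiazoacetates.

Step 8
Reactants: 10 methyl aryldiazoacetate
Product: 11 cis ester, methyl (2R,3S)-5-bromo-7-methoxy-2-[3-methoxy-4-(methoxymethoxy)phenyl]-2,3-dihydro-1-benzofuran-3-carboxylate
Conditions: Rh2(S-PTTL)4 (dirhodium tetrakis[N-phthaloyl-(S)-tert-leucinate], 2 mol %), toluene (0.02 M), −60 °C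
Reagents that add atoms: none
Why: Loss of N2 from 10 on the dirhodium catalyst gives a donor/acceptor rhodium carbenoid at C3, which inserts into one O-benzylic C–H bond in a concerted but asynchronous, hydride-shift-like event, the positive charge building at C2 being stabilised by O1 and by the para-oxygenated ring A. The closest known reaction type is the enantioselective intramolecular 1,5 C–H insertion of ortho-benzyloxy aryldiazoacetates on chiral dirhodium N-phthaloyl amino-carboxylates, which gives cis-2-aryl-2,3-dihydrobenzofuran-3-carboxylates. The dihydrofuran ring closes in the 1,5 insertion mode, through a five-membered cyclic transition state made of C3, C3a, C7a, O1 and C2, with C2–C3 as the only new skeletal bond. C2 is set by the catalyst, whose chiral carboxylate pocket selects one of the two enantiotopic benzylic hydrogens; C3 is set relative to C2 by the compact transition state, which should place ester and aryl cis under kinetic control, and is corrected in step 9. The step needs site selectivity for the benzylic C–H bond over the methoxy and OCH2O C–H bonds and over attack on ring A, and the substrate secures this because no other C–H bond can reach the carbenoid through a five-membered transition state. Low temperature and dilution should suppress carbenoid dimerisation.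

Step 9
Reactants: 11 cis ester
Product: 12 trans ester, methyl (2R,3R)-5-bromo-7-methoxy-2-[3-methoxy-4-(methoxymethoxy)phenyl]-2,3-dihydro-1-benzofuran-3-carboxylate
Conditions: NaOMe (0.3 equiv), MeOH–THF, rt
Reagents that add atoms: none
Why: Base-mediated epimerisation through the ester enolate should move the C3 ester to the less hindered trans position, while C2 stays fixed because expulsion of the O1 aryloxide from that enolate would be a stereoelectronically disfavoured 5-endo-trig closure run in reverse.

Step 10
Reactants: 12 trans ester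
Product: 13 trans alcohol, [(2R,3S)-5-bromo-7-methoxy-2-[3-methoxy-4-(methoxymethoxy)phenyl]-2,3-dihydro-1-benzofuran-3-yl]methanol
Conditions: LiBH4, THF, 0 °C to rt
Reagents that add atoms: none
Why: LiBH4 reduces the methyl ester to the primary alcohol without touching the aryl bromide or the acetal, and C3 keeps its trans arrangement (the descriptor changes from R to S by priority only).

Step 11
Reactants: 14 3,5-dihydroxybenzaldehyde
Product: 15 3,5-bis(methoxymethoxy)benzaldehyde
Conditions: MOMCl, iPr2NEt, CH2Cl2–DMF, 0 °C to rt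
Reagents that add atoms: chloromethyl methyl ether, COCCl
Why: Double Williamson-type O-alkylation gives the same acetal protection as on ring A, so that one final operation frees all three phenols.

Step 12
Reactants: 15 3,5-bis(methoxymethoxy)benzaldehyde
Product: 16 styrene, 1-ethenyl-3,5-bis(methoxymethoxy)benzene
Conditions: Ph3PCH3Br, KOtBu, THF, 0 °C to rt
Reagents that add atoms: methyltriphenylphosphonium bromide, C[P+](c1ccccc1)(c1ccccc1)c1ccccc1.[Br-]
Why: Wittig methylenation of a non-enolisable aryl aldehyde reliably gives the terminal alkene.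

Step 13
Reactants: 13 trans alcohol (aryl bromide); 16 1-ethenyl-3,5-bis(methoxymethoxy)benzene
Product: 17 tris-MOM gnetofuran A, [(2R,3S)-5-{(E)-2-[3,5-bis(methoxymethoxy)phenyl]ethenyl}-7-methoxy-2-[3-methoxy-4-(methoxymethoxy)phenyl]-2,3-dihydro-1-benzofuran-3-yl]methanol
Conditions: Pd2(dba)3 (2.5 mol %), [(t-Bu)3PH]BF4 (10 mol %), Cy2NMe, dioxane, 90 °C
Reagents that add atoms: none
Why: Mizoroki–Heck coupling (oxidative addition of the electron-rich aryl bromide to the bulky phosphine–palladium catalyst, syn insertion at the terminal alkene carbon, syn β-hydride elimination) should give the E-stilbene, with the free alcohol and both stereocentres as spectators.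

Step 14
Reactants: 17 tris-MOM gnetofuran A
Product: 18 gnetofuran A, 5-{(E)-2-[(2R,3S)-2-(4-hydroxy-3-methoxyphenyl)-3-(hydroxymethyl)-7-methoxy-2,3-dihydro-1-benzofuran-5-yl]ethenyl}benzene-1,3-diol
Conditions: HCl (1 M in MeOH), THF, rt to 40 °C
Reagents that add atoms: none
Why: Acid-catalysed acetal exchange with methanol removes the three MOM groups as dimethoxymethane under conditions too mild to ionise the C2–O1 benzylic ether, and any such ionisation would reclose to the trans isomer because C3 is fixed.

Compound list
1 | vanillin | COc1cc(C=O)ccc1O | starting material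
2 | 3-methoxy-4-(methoxymethoxy)benzaldehyde | COCOc1ccc(C=O)cc1OC | intermediate
3 | [3-methoxy-4-(methoxymethoxy)phenyl]methanol | COCOc1ccc(CO)cc1OC | intermediate
4 | 4-bromo-2-methoxyphenol | COc1cc(Br)ccc1O | starting material
5 | 4-bromo-2-iodo-6-methoxyphenol | COc1cc(Br)cc(I)c1O | intermediate
6 | 5-bromo-1-iodo-3-methoxy-2-{[3-methoxy-4-(methoxymethoxy)phenyl]methoxy}benzene | COCOc1ccc(COc2c(I)cc(Br)cc2OC)cc1OC | intermediate
7 | dimethyl malonate | COC(=O)CC(=O)OC | starting material
8 | dimethyl 2-(5-bromo-3-methoxy-2-{[3-methoxy-4-(methoxymethoxy)phenyl]methoxy}phenyl)propanedioate | COC(=O)C(C(=O)OC)c1cc(Br)cc(OC)c1OCc1ccc(OCOC)c(OC)c1 | intermediate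
9 | methyl 2-(5-bromo-3-methoxy-2-{[3-methoxy-4-(methoxymethoxy)phenyl]methoxy}phenyl)acetate | COC(=O)Cc1cc(Br)cc(OC)c1OCc1ccc(OCOC)c(OC)c1 | intermediate
10 | methyl 2-diazo-2-(5-bromo-3-methoxy-2-{[3-methoxy-4-(methoxymethoxy)phenyl]methoxy}phenyl)acetate | COC(=O)C(=[N+]=[N-])c1cc(Br)cc(OC)c1OCc1ccc(OCOC)c(OC)c1 | intermediate
11 | methyl (2R,3S)-5-bromo-7-methoxy-2-[3-methoxy-4-(methoxymethoxy)phenyl]-2,3-dihydro-1-benzofuran-3-carboxylate (cis) | COc1cc([C@@H]2Oc3c(OC)cc(Br)cc3[C@@H]2C(=O)OC)ccc1OCOC | intermediate
12 | methyl (2R,3R)-5-bromo-7-methoxy-2-[3-methoxy-4-(methoxymethoxy)phenyl]-2,3-dihydro-1-benzofuran-3-carboxylate (trans) | COc1cc([C@@H]2Oc3c(OC)cc(Br)cc3[C@H]2C(=O)OC)ccc1OCOC | intermediate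
13 | [(2R,3S)-5-bromo-7-methoxy-2-[3-methoxy-4-(methoxymethoxy)phenyl]-2,3-dihydro-1-benzofuran-3-yl]methanol (trans) | COc1cc([C@@H]2Oc3c(OC)cc(Br)cc3[C@H]2CO)ccc1OCOC | intermediate
14 | 3,5-dihydroxybenzaldehyde | O=Cc1cc(O)cc(O)c1 | starting material
15 | 3,5-bis(methoxymethoxy)benzaldehyde | COCOc1cc(C=O)cc(OCOC)c1 | intermediate
16 | 1-ethenyl-3,5-bis(methoxymethoxy)benzene | C=Cc1cc(OCOC)cc(OCOC)c1 | intermediate
17 | [(2R,3S)-5-{(E)-2-[3,5-bis(methoxymethoxy)phenyl]ethenyl}-7-methoxy-2-[3-methoxy-4-(methoxymethoxy)phenyl]-2,3-dihydro-1-benzofuran-3-yl]methanol | COc1cc([C@@H]2Oc3c(OC)cc(/C=C/c4cc(OCOC)cc(OCOC)c4)cc3[C@H]2CO)ccc1OCOC | intermediate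
18 | gnetofuran A | COc1cc([C@@H]2Oc3c(OC)cc(/C=C/c4cc(O)cc(O)c4)cc3[C@H]2CO)ccc1O | target

Total step count: 14
Longest linear sequence: 11 steps (steps 1, 2, 4, 5, 6, 7, 8, 9, 10, 13, 14, from vanillin)

Steps most likely to fail

Step 8. The catalyst may not tell the two enantiotopic benzylic hydrogens apart well enough, because the C7 methoxy group beside the benzyloxy oxygen forces the ether into a conformation unlike that of simpler substrates; part of the carbenoid may also be lost to dimerisation. The fallback moves stereocontrol from the catalyst to a covalently bound auxiliary and sets out from 9.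
- Saponification (LiOH, THF–H2O) gives the arylacetic acid F1.
- The auxiliary alcohol 2-hydroxy-1-(pyrrolidin-1-yl)propan-1-one F2, used as the enantiomer that delivers the (2R) dihydrobenzofuran, is made from the corresponding ethyl lactate and pyrrolidine and joined to F1 (EDC·HCl, DMAP, CH2Cl2) to give the lactamide ester F3.
- Diazo transfer (p-ABSA, DBU, MeCN) gives the diazo lactamide ester F4.
- Decomposition with Rh2(S-DOSP)4 or Rh2(R-DOSP)4 (dirhodium tetrakis[N-(4-dodecylbenzenesulfonyl)prolinate], whichever hand is matched with the auxiliary for 2R) gives the dihydrobenzofuran lactamide ester F5. Its C2 diastereomers can be separated on silica, so optical purity no longer depends on the catalyst alone.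
- NaOMe in MeOH exchanges the auxiliary for methyl and equilibrates C3, and the route is rejoined at 12.

Step 5. The copper-catalysed coupling may stall at the iodide, which is flanked by the bulky benzyloxy group, or drift to hydrodeiodination. The fallback replaces enolate arylation by acylation of an arylmagnesium and sets out from 6.
- Iodine–magnesium exchange (i-PrMgCl·LiCl, THF, −40 °C, at which the bromide is not exchanged) and addition to excess dimethyl oxalate at −78 °C gives the aryl glyoxylate F6.
- Condensation with tosylhydrazide (MeOH, 50 °C) gives the tosylhydrazone F7.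
- Bamford–Stevens elimination of sulfinate (DBU, CH2Cl2, rt) gives the diazo ester, so the route is rejoined at 10 and steps 6 and 7 are not needed.

Step 14. The methoxymethyl cation released beside three freshly freed phenols may alkylate the resorcinol ring, or the acid may add to or oligomerise the electron-rich stilbene. The fallback uses the acid before the stilbene exists and fluoride at the end, and sets out from 13.
- HCl in MeOH removes the single MOM group to give the bromo phenol alcohol F8.
- TBSCl and imidazole in DMF give the bis-silyl ether F9.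
- In parallel 14 is silylated (TBSCl, imidazole, DMF) to the bis-silyl aldehyde F10 and methylenated (Ph3PCH3Br, KOtBu, THF) to the bis-silyl styrene F11.
- Heck coupling of F9 with F11 under the conditions of step 13 gives the tetrakis-silyl ether F12.
- Bu4NF buffered with AcOH in THF at 0 °C frees all four hydroxy groups, and the route is rejoined at the target 18.

Further compounds
F1 | step 8 | 2-(5-bromo-3-methoxy-2-{[3-methoxy-4-(methoxymethoxy)phenyl]methoxy}phenyl)acetic acid | OC(=O)Cc1cc(Br)cc(OC)c1OCc1ccc(OCOC)c(OC)c1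
F2 | step 8 | 2-hydroxy-1-(pyrrolidin-1-yl)propan-1-one (one enantiomer; auxiliary stereocentre left unspecified in the SMILES of F2–F5) | CC(O)C(=O)N1CCCC1
F3 | step 8 | 1-oxo-1-(pyrrolidin-1-yl)propan-2-yl 2-(5-bromo-3-methoxy-2-{[3-methoxy-4-(methoxymethoxy)phenyl]methoxy}phenyl)acetate | CC(OC(=O)Cc1cc(Br)cc(OC)c1OCc1ccc(OCOC)c(OC)c1)C(=O)N1CCCC1
F4 | step 8 | 1-oxo-1-(pyrrolidin-1-yl)propan-2-yl 2-diazo-2-(5-bromo-3-methoxy-2-{[3-methoxy-4-(methoxymethoxy)phenyl]methoxy}phenyl)acetate | CC(OC(=O)C(=[N+]=[N-])c1cc(Br)cc(OC)c1OCc1ccc(OCOC)c(OC)c1)C(=O)N1CCCC1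
F5 | step 8 | 1-oxo-1-(pyrrolidin-1-yl)propan-2-yl (2R,3R)-5-bromo-7-methoxy-2-[3-methoxy-4-(methoxymethoxy)phenyl]-2,3-dihydro-1-benzofuran-3-carboxylate | COc1cc([C@@H]2Oc3c(OC)cc(Br)cc3[C@H]2C(=O)OC(C)C(=O)N4CCCC4)ccc1OCOC
F6 | step 5 | methyl 2-(5-bromo-3-methoxy-2-{[3-methoxy-4-(methoxymethoxy)phenyl]methoxy}phenyl)-2-oxoacetate | COC(=O)C(=O)c1cc(Br)cc(OC)c1OCc1ccc(OCOC)c(OC)c1
F7 | step 5 | methyl 2-(5-bromo-3-methoxy-2-{[3-methoxy-4-(methoxymethoxy)phenyl]methoxy}phenyl)-2-[2-(4-methylbenzenesulfonyl)hydrazinylidene]acetate | COC(=O)C(=NNS(=O)(=O)c1ccc(C)cc1)c1cc(Br)cc(OC)c1OCc1ccc(OCOC)c(OC)c1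
F8 | step 14 | 4-[(2R,3S)-5-bromo-3-(hydroxymethyl)-7-methoxy-2,3-dihydro-1-benzofuran-2-yl]-2-methoxyphenol | COc1cc([C@@H]2Oc3c(OC)cc(Br)cc3[C@H]2CO)ccc1O
F9 | step 14 | (2R,3S)-5-bromo-2-[4-(tert-butyldimethylsilyloxy)-3-methoxyphenyl]-3-[(tert-butyldimethylsilyloxy)methyl]-7-methoxy-2,3-dihydro-1-benzofuran | COc1cc([C@@H]2Oc3c(OC)cc(Br)cc3[C@H]2CO[Si](C)(C)C(C)(C)C)ccc1O[Si](C)(C)C(C)(C)C
F10 | step 14 | 3,5-bis(tert-butyldimethylsilyloxy)benzaldehyde | CC(C)(C)[Si](C)(C)Oc1cc(C=O)cc(O[Si](C)(C)C(C)(C)C)c1
F11 | step 14 | 1-ethenyl-3,5-bis(tert-butyldimethylsilyloxy)benzene | C=Cc1cc(O[Si](C)(C)C(C)(C)C)cc(O[Si](C)(C)C(C)(C)C)c1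
F12 | step 14 | tetrakis(tert-butyldimethylsilyl) ether of gnetofuran A (both resorcinol oxygens, the ring A phenol and the primary alcohol silylated; 2R,3S, E) | COc1cc([C@@H]2Oc3c(OC)cc(/C=C/c4cc(O[Si](C)(C)C(C)(C)C)cc(O[Si](C)(C)C(C)(C)C)c4)cc3[C@H]2CO[Si](C)(C)C(C)(C)C)ccc1O[Si](C)(C)C(C)(C)C
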